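**Strategy**

Both rings are closed last. The pyran (O2, C1, C8a, C4a, C4, C3; isochromene numbering) is a doubly vinylogous ester fused to the cyclohexenedione ring: C8a is α to the C8 ketone, C4a is β to the C6 ketone, and O2 is the enol oxygen of a C3 methyl ketone. The precursor is therefore an open chain on the lactate-derived quaternary C7, which already carries the linoleate: an enaminone arm (C8–C8a–C1) and a masked ynone/methyl ketone arm (C6–C5–C4a–C4–C3). Oxidation of two carbinols unveils ynone and ketone; Michael addition (C4a–C8a) and enol attack on C1 with loss of dimethylamine (O2–C1) then build the bicycle in one flask, with the polarity of the polyketide aldol.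

Key step: step 8

Remark: C7 of the target is read as R (O > C8 > C6 > CH3); atom labels C1–C8a refer to the isochromene numbering of the target throughout.
Remark: the two secondary carbinol carbons of the side arm are carried as epimer mixtures (racemic pentynol, unselective aldol carbinol), because both become carbonyl groups in step 8.

**Route**

Step 1
Reactants: 1 rac-pent-4-yn-2-ol
Product: 3 5-[(triethylsilyl)oxy]hex-2-ynal, via silyl ether 2 (not isolated)
Conditions: n-BuLi (1.0 equiv), THF, −78 °C; Et3SiCl, to 0 °C; n-BuLi (1.05 equiv), −78 °C; DMF, to 0 °C; inverse quench into aq. KH2PO4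
Reagents that add atoms: chlorotriethylsilane CC[Si](Cl)(CC)CC; N,N-dimethylformamide CN(C)C=O
Why: Silylation of the lithium alkoxide and formylation of the lithium acetylide with DMF are run in one flask (standard ynal synthesis), the buffered inverse quench keeping the liberated dimethylamine from adding to the ynal; the carbinol centre may stay racemic because it is oxidised in step 8.

Step 2
Reactants: 4 (S)-lactic acid; 5 pivalaldehyde
Product: 6 (2S,5S)-2-tert-butyl-5-methyl-1,3-dioxolan-4-one
Conditions: TsOH·H2O (cat.), H2SO4 (cat.), pentane, reflux, Dean–Stark; crystallisation at −78 °C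
Reagents that add atoms: none
Why: Acid-catalysed acetalisation with azeotropic removal of water should favour the cis acetal, which is purified by low-temperature crystallisation; the lactate centre is not touched, and the acetal centre, set under thermodynamic control, stores the chirality for the next step (self-regeneration of stereocentres).

Step 3
Reactants: 6 (2S,5S)-2-tert-butyl-5-methyl-1,3-dioxolan-4-one; 3 5-[(triethylsilyl)oxy]hex-2-ynal
Product: 8 (2S,5R)-5-{1,5-bis[(triethylsilyl)oxy]hex-2-yn-1-yl}-2-tert-butyl-5-methyl-1,3-dioxolan-4-one, via lithium aldolate 7 (not isolated)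
Conditions: LiN(iPr)2, THF, −78 °C; 3; then Et3SiOTf, −78 to −40 °C
Reagents that add atoms: triethylsilyl trifluoromethanesulfonate CC[Si](CC)(CC)OS(=O)(=O)C(F)(F)F
Why: Aldol addition of the lithium enolate to the aldehyde carbon of the ynal should take place on the face opposite the tert-butyl group, so the new C–C bond takes the place of the lactate hydrogen with retention and fixes the quaternary centre (later C7); in-situ silylation of the aldolate blocks retro-aldol cleavage, and the two carbinol centres are epimer mixtures of no consequence.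

Step 4
Reactants: 8 (2S,5R)-5-{1,5-bis[(triethylsilyl)oxy]hex-2-yn-1-yl}-2-tert-butyl-5-methyl-1,3-dioxolan-4-one
Product: 9 (2R)-2-hydroxy-N-methoxy-N,2-dimethyl-3,7-bis[(triethylsilyl)oxy]oct-4-ynamide
Conditions: MeNH(OMe)·HCl, i-PrMgCl, THF, −20 to 0 °C
Reagents that add atoms: N,O-dimethylhydroxylamine hydrochloride CNOC.Cl
Why: The chloromagnesium amide opens the acetal-activated lactone carbonyl to the Weinreb amide (ester aminolysis), and the hemiacetal left on the tertiary oxygen loses pivalaldehyde on work-up; the quaternary centre has no α-hydrogen and cannot epimerise.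

Step 5
Reactants: 9 (2R)-2-hydroxy-N-methoxy-N,2-dimethyl-3,7-bis[(triethylsilyl)oxy]oct-4-ynamide; 10 (9Z,12Z)-octadeca-9,12-dienoyl chloride (linoleoyl chloride)
Product: 11 (2R)-1-[methoxy(methyl)amino]-2-methyl-1-oxo-3,7-bis[(triethylsilyl)oxy]oct-4-yn-2-yl (9Z,12Z)-octadeca-9,12-dienoate
Conditions: DMAP, pyridine, CH2Cl2, 0 to 40 °C
Reagents that add atoms: none
Why: DMAP-catalysed acylation of the only free hydroxyl installs the linoleate on the tertiary oxygen before any secondary hydroxyl is set free; the neutral conditions avoid an alkoxide that could provoke silyl migration and leave the skipped Z,Z-diene alone.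

Step 6
Reactants: 11 (2R)-1-[methoxy(methyl)amino]-2-methyl-1-oxo-3,7-bis[(triethylsilyl)oxy]oct-4-yn-2-yl (9Z,12Z)-octadeca-9,12-dienoate
Product: 13 (1E,4R)-1-(dimethylamino)-4-methyl-3-oxo-5,9-bis[(triethylsilyl)oxy]dec-1-en-6-yn-4-yl (9Z,12Z)-octadeca-9,12-dienoate, via terminal ynone 12 (not isolated)
Conditions: HC≡CMgBr (3 equiv), THF, 0 °C to rt; AcOH, −20 °C; then Me2NH (2 M in THF), 0 °C
Reagents that add atoms: ethynylmagnesium bromide C#C[Mg]Br; dimethylamine CNC
Why: Alkynyl Grignard addition to the Weinreb amide stops at the chelated tetrahedral adduct (the tertiary-alkyl ester is far less electrophilic), protonation releases the terminal ynone, and conjugate addition of dimethylamine to this unhindered ynone should give the (E)-enaminone, a stable vinylogous amide that carries C8a as a latent nucleophile and C1 at the aldehyde oxidation level.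

Step 7
Reactants: 13 (1E,4R)-1-(dimethylamino)-4-methyl-3-oxo-5,9-bis[(triethylsilyl)oxy]dec-1-en-6-yn-4-yl (9Z,12Z)-octadeca-9,12-dienoate
Product: 14 (1E,4R)-1-(dimethylamino)-5,9-dihydroxy-4-methyl-3-oxodec-1-en-6-yn-4-yl (9Z,12Z)-octadeca-9,12-dienoate
Conditions: Et3N·3HF, MeCN/THF, 0 °C to rt; crude product taken on directly
Reagents that add atoms: none
Why: The nearly neutral amine–HF complex should cleave both secondary triethylsilyl ethers while the vinylogous amide, the alkyne and the tertiary ester persist; the absence of base and of strong acid is meant to suppress acyl shift to the freed C6 hydroxyl and addition of that hydroxyl to the enaminone.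

Step 8
Reactants: 14 (1E,4R)-1-(dimethylamino)-5,9-dihydroxy-4-methyl-3-oxodec-1-en-6-yn-4-yl (9Z,12Z)-octadeca-9,12-dienoate
Product: 17 (7R)-3,7-dimethyl-6,8-dioxo-7,8-dihydro-6H-isochromen-7-yl (9Z,12Z)-octadeca-9,12-dienoate, via diketo ynone 15 (not isolated), via aminomethylene dione 16 (not isolated)
Conditions: Dess–Martin periodinane (2.5 equiv), CH2Cl2, 0 °C to rt; then AcOH (5 equiv), 35 °C
Reagents that add atoms: none
Why: The periodinane oxidises both secondary carbinols, unveiling the C6 ynone and the C3 methyl ketone at once; the enaminone α-carbon C8a then adds to the ynone β-carbon C4a (6-endo-dig Michael addition, closing the carbocycle) and proton transfer gives the 2-aminomethylene cyclohexenedione 16. Under acetic acid the conjugated enol of the C3 ketone attacks C1 (6-endo-trig on the vinylogous amide, 6-exo-trig on its iminium form) and dimethylamine is expelled, closing the pyran, so C4a–C8a and O2–C1 are formed in one flask. The closest known chemistry is the tandem oxidation–heteroannulation of propargylic alcohols with enamines (first stage of the Bohlmann–Rahtz synthesis), joined to the oxygen-for-nitrogen ring closure used to make chromones and pyrans from enaminones. No stereocentre is formed; C7 is quaternary, non-enolisable and set in step 3, so it cannot scramble. The step needs Michael rather than anti-Michael attack (only C4a is β to the carbonyl and gives a six-membered ring) and O- rather than C-cyclisation of the acetonyl group (the conjugated enol through C4 brings only oxygen within reach of C1). Keeping C5 sp-hybridised until C4a–C8a exists excludes the C5-to-C1 aldol and the 4-pyranone closure that a free triketone would suffer.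

**Compound list**

1 | rac-pent-4-yn-2-ol | CC(O)CC#C | starting material
2 | triethyl(pent-4-yn-2-yloxy)silane (racemic) | CC(CC#C)O[Si](CC)(CC)CC | intermediate
3 | 5-[(triethylsilyl)oxy]hex-2-ynal (racemic) | CC(CC#CC=O)O[Si](CC)(CC)CC | intermediate
4 | (S)-lactic acid | C[C@H](O)C(=O)O | starting material
5 | pivalaldehyde | CC(C)(C)C=O | starting material
6 | (2S,5S)-2-tert-butyl-5-methyl-1,3-dioxolan-4-one (cis) | C[C@@H]1O[C@H](C(C)(C)C)OC1=O | intermediate
7 | (2S,5R)-2-tert-butyl-5-{1-hydroxy-5-[(triethylsilyl)oxy]hex-2-yn-1-yl}-5-methyl-1,3-dioxolan-4-one, present as its lithium alkoxide, epimers at both side-chain carbinol carbons | C[C@]1(C(O)C#CCC(C)O[Si](CC)(CC)CC)O[C@H](C(C)(C)C)OC1=O | intermediate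
8 | (2S,5R)-5-{1,5-bis[(triethylsilyl)oxy]hex-2-yn-1-yl}-2-tert-butyl-5-methyl-1,3-dioxolan-4-one, epimers at both silyloxy carbons | C[C@]1(C(O[Si](CC)(CC)CC)C#CCC(C)O[Si](CC)(CC)CC)O[C@H](C(C)(C)C)OC1=O | intermediate
9 | (2R)-2-hydroxy-N-methoxy-N,2-dimethyl-3,7-bis[(triethylsilyl)oxy]oct-4-ynamide, epimers at C3 and C7 | CON(C)C(=O)[C@](C)(O)C(O[Si](CC)(CC)CC)C#CCC(C)O[Si](CC)(CC)CC | intermediate
10 | (9Z,12Z)-octadeca-9,12-dienoyl chloride (linoleoyl chloride) | CCCCC/C=C\C/C=C\CCCCCCCC(=O)Cl | starting material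
11 | (2R)-1-[methoxy(methyl)amino]-2-methyl-1-oxo-3,7-bis[(triethylsilyl)oxy]oct-4-yn-2-yl (9Z,12Z)-octadeca-9,12-dienoate, epimers at C3 and C7 | CCCCC/C=C\C/C=C\CCCCCCCC(=O)O[C@@](C)(C(=O)N(C)OC)C(O[Si](CC)(CC)CC)C#CCC(C)O[Si](CC)(CC)CC | intermediate
12 | (4R)-4-methyl-3-oxo-5,9-bis[(triethylsilyl)oxy]deca-1,6-diyn-4-yl (9Z,12Z)-octadeca-9,12-dienoate, epimers at C5 and C9 | CCCCC/C=C\C/C=C\CCCCCCCC(=O)O[C@@](C)(C(=O)C#C)C(O[Si](CC)(CC)CC)C#CCC(C)O[Si](CC)(CC)CC | intermediate
13 | (1E,4R)-1-(dimethylamino)-4-methyl-3-oxo-5,9-bis[(triethylsilyl)oxy]dec-1-en-6-yn-4-yl (9Z,12Z)-octadeca-9,12-dienoate, epimers at C5 and C9 | CCCCC/C=C\C/C=C\CCCCCCCC(=O)O[C@@](C)(C(=O)/C=C/N(C)C)C(O[Si](CC)(CC)CC)C#CCC(C)O[Si](CC)(CC)CC | intermediate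
14 | (1E,4R)-1-(dimethylamino)-5,9-dihydroxy-4-methyl-3-oxodec-1-en-6-yn-4-yl (9Z,12Z)-octadeca-9,12-dienoate, epimers at C5 and C9 | CCCCC/C=C\C/C=C\CCCCCCCC(=O)O[C@@](C)(C(=O)/C=C/N(C)C)C(O)C#CCC(C)O | intermediate
15 | (1E,4S)-1-(dimethylamino)-4-methyl-3,5,9-trioxodec-1-en-6-yn-4-yl (9Z,12Z)-octadeca-9,12-dienoate | CCCCC/C=C\C/C=C\CCCCCCCC(=O)O[C@@](C)(C(=O)/C=C/N(C)C)C(=O)C#CCC(C)=O | intermediate
16 | (1R)-3-[(dimethylamino)methylidene]-1-methyl-2,6-dioxo-4-(2-oxopropyl)cyclohex-4-en-1-yl (9Z,12Z)-octadeca-9,12-dienoate | CCCCC/C=C\C/C=C\CCCCCCCC(=O)O[C@]1(C)C(=O)C=C(CC(C)=O)C(=CN(C)C)C1=O | intermediate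
17 | (7R)-3,7-dimethyl-6,8-dioxo-7,8-dihydro-6H-isochromen-7-yl (9Z,12Z)-octadeca-9,12-dienoate | CCCCC/C=C\C/C=C\CCCCCCCC(=O)O[C@]1(C)C(=O)C=C2C=C(C)OC=C2C1=O | target

**Count and risks**

Total step count: 8. Longest linear sequence: 7 steps (from 4 through steps 2–8; equally from 1 through steps 1 and 3–8).

Steps most likely to fail:

Step 8. The periodinane may attack the electron-rich enaminone, or the C3 hydroxyl may add to C1 before it has been oxidised, which would lock the pyran at the wrong oxidation level. The fallback makes the enaminone only after both oxidations and sets out from 11. Ethynylmagnesium bromide with a cold acidic work-up should give ynone 12, now isolated. Et3N·3HF should then free (4R)-5,9-dihydroxy-4-methyl-3-oxodeca-1,6-diyn-4-yl (9Z,12Z)-octadeca-9,12-dienoate F1. Dess–Martin periodinane should oxidise both carbinols to (4S)-4-methyl-3,5,9-trioxodeca-1,6-diyn-4-yl (9Z,12Z)-octadeca-9,12-dienoate F2. One equivalent of dimethylamine at −78 °C should add to the unhindered terminal ynone much faster than to the substituted one and give 15, where the fallback rejoins the route; 15 should close to 17 on warming with AcOH.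

Step 7. Once the C6 hydroxyl is free, the linoleoyl group may shift from the tertiary to the neighbouring secondary oxygen. The fallback postpones the ester to the end and sets out from 9.
- t-BuMe2SiOTf and 2,6-lutidine should give (2R)-2-[(tert-butyldimethylsilyl)oxy]-N-methoxy-N,2-dimethyl-3,7-bis[(triethylsilyl)oxy]oct-4-ynamide F3.
- Ethynylmagnesium bromide should give (4R)-4-[(tert-butyldimethylsilyl)oxy]-4-methyl-5,9-bis[(triethylsilyl)oxy]deca-1,6-diyn-3-one F4.
- Dimethylamine should give (1E,4R)-4-[(tert-butyldimethylsilyl)oxy]-1-(dimethylamino)-4-methyl-5,9-bis[(triethylsilyl)oxy]dec-1-en-6-yn-3-one F5.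
- Et3N·3HF should remove only the two secondary triethylsilyl groups and give (1E,4R)-4-[(tert-butyldimethylsilyl)oxy]-1-(dimethylamino)-5,9-dihydroxy-4-methyldec-1-en-6-yn-3-one F6.
- The oxidative cascade of step 8 should pass through (1E,4S)-4-[(tert-butyldimethylsilyl)oxy]-1-(dimethylamino)-4-methyldec-1-en-6-yne-3,5,9-trione F7 and (2R)-2-[(tert-butyldimethylsilyl)oxy]-4-[(dimethylamino)methylidene]-2-methyl-5-(2-oxopropyl)cyclohex-5-ene-1,3-dione F8 to (7R)-7-[(tert-butyldimethylsilyl)oxy]-3,7-dimethyl-6H-isochromene-6,8(7H)-dione F9.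
- HF·pyridine should free (7R)-7-hydroxy-3,7-dimethyl-6H-isochromene-6,8(7H)-dione F10.
- Acylation of this tertiary alcohol with 10, DMAP and pyridine, an established way to esterify 7-hydroxy-isochromenediones, should give 17, where the fallback rejoins the route.

Step 6. The alkynyl Grignard reagent may attack the linoleate carbonyl in competition with the hindered amide. The fallback builds the C8 arm without any organometallic step after esterification and sets out from 9. Excess MeMgBr should give (3R)-3-hydroxy-3-methyl-4,8-bis[(triethylsilyl)oxy]non-5-yn-2-one F11. Acylation with 10, DMAP and pyridine should give (3R)-3-methyl-2-oxo-4,8-bis[(triethylsilyl)oxy]non-5-yn-3-yl (9Z,12Z)-octadeca-9,12-dienoate F12. Condensation of its only methyl ketone with N,N-dimethylformamide dimethyl acetal at 80 °C should give enaminone 13, where the fallback rejoins the route.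

**Further compounds**

F1 | step 8 | (4R)-5,9-dihydroxy-4-methyl-3-oxodeca-1,6-diyn-4-yl (9Z,12Z)-octadeca-9,12-dienoate | CCCCC/C=C\C/C=C\CCCCCCCC(=O)O[C@@](C)(C(=O)C#C)C(O)C#CCC(C)O
F2 | step 8 | (4S)-4-methyl-3,5,9-trioxodeca-1,6-diyn-4-yl (9Z,12Z)-octadeca-9,12-dienoate | CCCCC/C=C\C/C=C\CCCCCCCC(=O)O[C@@](C)(C(=O)C#C)C(=O)C#CCC(C)=O
F3 | step 7 | (2R)-2-[(tert-butyldimethylsilyl)oxy]-N-methoxy-N,2-dimethyl-3,7-bis[(triethylsilyl)oxy]oct-4-ynamide | CON(C)C(=O)[C@](C)(O[Si](C)(C)C(C)(C)C)C(O[Si](CC)(CC)CC)C#CCC(C)O[Si](CC)(CC)CC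
F4 | step 7 | (4R)-4-[(tert-butyldimethylsilyl)oxy]-4-methyl-5,9-bis[(triethylsilyl)oxy]deca-1,6-diyn-3-one | C#CC(=O)[C@](C)(O[Si](C)(C)C(C)(C)C)C(O[Si](CC)(CC)CC)C#CCC(C)O[Si](CC)(CC)CC
F5 | step 7 | (1E,4R)-4-[(tert-butyldimethylsilyl)oxy]-1-(dimethylamino)-4-methyl-5,9-bis[(triethylsilyl)oxy]dec-1-en-6-yn-3-one | CN(C)/C=C/C(=O)[C@](C)(O[Si](C)(C)C(C)(C)C)C(O[Si](CC)(CC)CC)C#CCC(C)O[Si](CC)(CC)CC
F6 | step 7 | (1E,4R)-4-[(tert-butyldimethylsilyl)oxy]-1-(dimethylamino)-5,9-dihydroxy-4-methyldec-1-en-6-yn-3-one | CN(C)/C=C/C(=O)[C@](C)(O[Si](C)(C)C(C)(C)C)C(O)C#CCC(C)O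
F7 | step 7 | (1E,4S)-4-[(tert-butyldimethylsilyl)oxy]-1-(dimethylamino)-4-methyldec-1-en-6-yne-3,5,9-trione | CN(C)/C=C/C(=O)[C@](C)(O[Si](C)(C)C(C)(C)C)C(=O)C#CCC(C)=O
F8 | step 7 | (2R)-2-[(tert-butyldimethylsilyl)oxy]-4-[(dimethylamino)methylidene]-2-methyl-5-(2-oxopropyl)cyclohex-5-ene-1,3-dione | C[Si](C)(C(C)(C)C)O[C@]1(C)C(=O)C=C(CC(C)=O)C(=CN(C)C)C1=O
F9 | step 7 | (7R)-7-[(tert-butyldimethylsilyl)oxy]-3,7-dimethyl-6H-isochromene-6,8(7H)-dione | C[Si](C)(C(C)(C)C)O[C@]1(C)C(=O)C=C2C=C(C)OC=C2C1=O
F10 | step 7 | (7R)-7-hydroxy-3,7-dimethyl-6H-isochromene-6,8(7H)-dione | O[C@]1(C)C(=O)C=C2C=C(C)OC=C2C1=O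
F11 | step 6 | (3R)-3-hydroxy-3-methyl-4,8-bis[(triethylsilyl)oxy]non-5-yn-2-one | CC(=O)[C@](C)(O)C(O[Si](CC)(CC)CC)C#CCC(C)O[Si](CC)(CC)CC
F12 | step 6 | (3R)-3-methyl-2-oxo-4,8-bis[(triethylsilyl)oxy]non-5-yn-3-yl (9Z,12Z)-octadeca-9,12-dienoate | CCCCC/C=C\C/C=C\CCCCCCCC(=O)O[C@@](C)(C(C)=O)C(O[Si](CC)(CC)CC)C#CCC(C)O[Si](CC)(CC)CC
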